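**Retrosynthetic overview**
1. Target ⇒ C11–O disconnection: Schenck ene reaction of singlet oxygen on the ring B isopropylidene enone. The angelate ester C–O bond ⇒ diol enone + angelic acid.
2. Isopropylidene enone ⇒ aldol condensation of the ring B C8 ketone with acetone at C7.
3. 3β,4α-Diol (C4–O bond; C3, C4 and C5 stereocentres) ⇒ one-flask borane reduction/hydroboration–oxidation of a 4-methyl-Δ4-3-enone whose ring B ketone is masked as a dioxolane.
4. Bicyclic enone ⇒ auxiliary-controlled Michael addition, then aldol condensation (Robinson annulation), of a methylcyclohexanedione mono-ketal with ethyl vinyl ketone. Ring B comes with the starting ketone; ring A is closed second.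

Assumption: racemic 7-methyl-1,4-dioxaspiro[4.5]decan-8-one (1) is bought as a catalogue compound (otherwise it is one methylation from 1,4-dioxaspiro[4.5]decan-8-one).
Numbering: eudesmane numbering is used for the decalins. Ring A = C1–C5 and C10; ring B = C5–C10; C14 = methyl on C10; C15 = methyl on C4; C11–C13 = three-carbon unit on C7; β = face of C14.

**Step 1**
Reactants: 1 7-methyl-1,4-dioxaspiro[4.5]decan-8-one (racemic); 2 (R)-1-phenylethylamine; 3 ethyl vinyl ketone (pent-1-en-3-one)
Product: 6 (7R)-7-methyl-7-(3-oxopentyl)-1,4-dioxaspiro[4.5]decan-8-one, via ketimine 4 (not isolated), via Michael adduct ketimine 5 (not isolated)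
Conditions: 2 (1.05 equiv), TsOH·H2O (1 mol %), toluene, reflux, Dean–Stark; then 3 (1.5 equiv), THF, 40 °C, 3 d; then AcOH/H2O (1:4), rt, 2 h
Reagents that add atoms: water, O
Why: d'Angelo deracemizing Michael addition, in which ketimine 4 reacts through its more substituted secondary enamine and adds to the enone in a chair-like aza-ene transition state on the face away from the phenyl group of the (R)-auxiliary, so the quaternary C10 is set as R whatever the configuration of racemic 1 (typically ≥ 90% ee, to be raised by recrystallising diol 12), and the dioxolane survives the mild acetic acid hydrolysis.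

**Step 2**
Reactants: 6 (7R)-7-methyl-7-(3-oxopentyl)-1,4-dioxaspiro[4.5]decan-8-one
Product: 8 (10R)-8,8-ethylenedioxy-11,12,13-trinoreudesm-4-en-3-one, via bicyclic ketol 7 (not isolated)
Conditions: NaOMe (0.5 equiv), MeOH, 60 °C, 8 h
Reagents that add atoms: none
Why: Intramolecular aldol condensation (second half of the Robinson annulation) of the ethyl ketone onto the ring ketone closes ring A as the tetrasubstituted C4=C5 enone, with no stereocentre touched and the dioxolane inert to methoxide.

**Step 3**
Reactants: 8 (10R)-8,8-ethylenedioxy-11,12,13-trinoreudesm-4-en-3-one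
Product: 12 3β,4α-dihydroxy-11,12,13-trinor-5α-eudesman-8-one, via allyloxyborane 9 (not isolated), via organoborane 10 (not isolated), via diol ketal 11 (not isolated)
Conditions: BH3·THF (4 equiv), THF, 0 → 45 °C, 16 h; 3 M NaOH, 30% H2O2, 0 → 40 °C; Na2SO3 (aq); then 3 M HCl, THF, rt, 4 h
Reagents that add atoms: hydrogen peroxide, OO; water, O
Why: Proposed new method: one-flask reductive oxygenation of a fully substituted 4-methyl-Δ4-3-enone, in which BH3 first reduces C3=O by axial hydride delivery on the α face to the 3β-allyloxyborane 9, whose oxygen substituent polarises the tetrasubstituted C4=C5 bond so that a second B–H adds with boron at C4 (the carbon next to oxygen and the less hindered one, C5 being flanked by quaternary C10) and syn hydrogen at C5 on the α face, anti to both the 3β-O–B group and the axial C14 methyl (organoborane 10, trans ring fusion, the trans-diequatorial O–B/C–B pair being unable to eliminate), after which alkaline H2O2 converts C4–B into C4–OH with retention (three stereocentres set in 11) and aqueous HCl unmasks the C8 ketone; the closest known reaction type is the hydroboration–oxidation of trisubstituted cyclic enones and Δ4-3-keto steroids to trans-3β,4α-diols, which has not been shown for a tetrasubstituted α-methyl enone where a tertiary C–B bond and a tertiary carbinol must form.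

**Step 4**
Reactants: 12 3β,4α-dihydroxy-11,12,13-trinor-5α-eudesman-8-one; 13 acetone
Product: 16 3β,4α,11-trihydroxy-5α-eudesman-8-one (C7 epimers), via trilithium enolate 14 (not isolated), via trilithium aldolate 15 (not isolated)
Conditions: LiN(iPr)2 (3.3 equiv), THF, −78 °C, 1 h; 13 (5 equiv), −78 °C, 30 min; AcOH, −78 °C
Reagents that add atoms: none
Why: Directed crossed aldol addition, in which two equivalents of base deprotonate the hydroxyls and the third forms the kinetic C7 enolate (C9 is neopentylic, next to quaternary C10), which adds to acetone at low temperature; the new C7 centre is an epimer mixture that is erased in step 5.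

**Step 5**
Reactants: 16 3β,4α,11-trihydroxy-5α-eudesman-8-one (C7 epimers)
Product: 17 3β,4α-dihydroxy-5α-eudesm-7(11)-en-8-one
Conditions: TsOH·H2O (10 mol %), toluene, 50 °C, 3 h
Reagents that add atoms: none
Why: Acid-catalysed dehydration of a tertiary β-hydroxy ketone (completing the aldol condensation) runs through the enol far faster than ionisation of the C4 tertiary alcohol, which is deactivated by the adjacent C3 hydroxyl, and equilibrates to the conjugated isopropylidene isomer.

**Step 6**
Reactants: 17 3β,4α-dihydroxy-5α-eudesm-7(11)-en-8-one; 18 angelic acid [(Z)-2-methylbut-2-enoic acid]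
Product: 19 3β-angeloyloxy-4α-hydroxy-5α-eudesm-7(11)-en-8-one
Conditions: 18 (3 equiv), 2,4,6-Cl3C6H2COCl (3 equiv), Et3N (6 equiv), toluene, rt, 2 h; then 17, 80 °C, 24 h
Reagents that add atoms: none
Why: Yamaguchi-type esterification through the mixed 2,4,6-trichlorobenzoic angelic anhydride without DMAP acylates only the secondary equatorial 3β-hydroxyl (the tertiary 4α-hydroxyl is inert) and is the established way to attach an angelate without Z to E isomerisation; reaction is at oxygen, so C3 is retained.

**Step 7**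
Reactants: 19 3β-angeloyloxy-4α-hydroxy-5α-eudesm-7(11)-en-8-one
Product: 20 (3S,4S,5R,10R)-4-hydroxy-11-hydroperoxy-8-oxoeudesm-6-en-3-yl (Z)-2-methylbut-2-enoate (3β-angeloyloxy-4α-hydroxy-11-hydroperoxy-5α-eudesm-6-en-8-one)
Conditions: O2, hν (white LEDs), 5,10,15,20-tetraphenylporphyrin (1 mol %), CH2Cl2, 0 °C, 8 h
Reagents that add atoms: dioxygen, O=O
Why: Schenck ene reaction of singlet oxygen with an s-cis α,β-unsaturated ketone, for which the gem rule places oxygen on the β-carbon C11 and removes hydrogen from the alkyl group on the α-carbon (axial C6–H), giving the conjugated 11-hydroperoxy-6-en-8-one, while the electron-poor angelate alkene reacts much more slowly and no stereocentre is formed or touched.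

**Compound list**
1 | 7-methyl-1,4-dioxaspiro[4.5]decan-8-one (racemic) | CC1CC2(CCC1=O)OCCO2 | starting material
2 | (R)-1-phenylethylamine | C[C@@H](N)c1ccccc1 | starting material
3 | ethyl vinyl ketone (pent-1-en-3-one) | CCC(=O)C=C | starting material
4 | N-[(R)-1-phenylethyl] ketimine of 1 (C7 epimers, in equilibrium with the secondary enamine) | CC1CC2(CCC1=N[C@H](C)c1ccccc1)OCCO2 | intermediate
5 | N-[(R)-1-phenylethyl] ketimine of 6 at the ring ketone | CCC(=O)CC[C@]1(C)CC2(CCC1=N[C@H](C)c1ccccc1)OCCO2 | intermediate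
6 | (7R)-7-methyl-7-(3-oxopentyl)-1,4-dioxaspiro[4.5]decan-8-one | CCC(=O)CC[C@]1(C)CC2(CCC1=O)OCCO2 | intermediate
7 | (10R)-8,8-ethylenedioxy-5-hydroxy-11,12,13-trinoreudesman-3-one (C4 and C5 epimers) | O=C1CC[C@]2(C)CC3(OCCO3)CCC2(O)C1C | intermediate
8 | (10R)-8,8-ethylenedioxy-11,12,13-trinoreudesm-4-en-3-one (ring A 4-methyl-Δ4-3-enone, ring B C8 dioxolane, 10β-methyl) | O=C1CC[C@]2(C)CC3(OCCO3)CCC2=C1C | intermediate
9 | 3β-(boryloxy)-8,8-ethylenedioxy-11,12,13-trinoreudesm-4-ene (drawn as the monomeric RO–BH2 species) | BO[C@H]1CC[C@]2(C)CC3(OCCO3)CCC2=C1C | intermediate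
10 | 4α-boryl-3β-(boryloxy)-8,8-ethylenedioxy-11,12,13-trinor-5α-eudesmane (4β-methyl; drawn as monomeric BH2 species) | BO[C@H]1CC[C@]2(C)CC3(OCCO3)CC[C@H]2[C@]1(C)B | intermediate
11 | 8,8-ethylenedioxy-11,12,13-trinor-5α-eudesmane-3β,4α-diol (4β-methyl) | O[C@H]1CC[C@]2(C)CC3(OCCO3)CC[C@H]2[C@]1(C)O | intermediate
12 | 3β,4α-dihydroxy-11,12,13-trinor-5α-eudesman-8-one [(4aR,5S,6S,8aR)-5,6-dihydroxy-5,8a-dimethyloctahydronaphthalen-2(1H)-one] | O[C@H]1CC[C@]2(C)CC(=O)CC[C@H]2[C@]1(C)O | intermediate
13 | acetone | CC(C)=O | starting material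
14 | trilithium 3β,4α-dioxido-C7 enolate of 12 | [Li]O[C@H]1CC[C@]2(C)CC(O[Li])=CC[C@H]2[C@]1(C)O[Li] | intermediate
15 | trilithium alkoxide of 16 (C7 epimers) | [Li]O[C@H]1CC[C@]2(C)CC(=O)C(C(C)(C)O[Li])C[C@H]2[C@]1(C)O[Li] | intermediate
16 | 3β,4α,11-trihydroxy-5α-eudesman-8-one (C7 epimers) | O[C@H]1CC[C@]2(C)CC(=O)C(C(C)(C)O)C[C@H]2[C@]1(C)O | intermediate
17 | 3β,4α-dihydroxy-5α-eudesm-7(11)-en-8-one | O[C@H]1CC[C@]2(C)CC(=O)C(=C(C)C)C[C@H]2[C@]1(C)O | intermediate
18 | angelic acid [(Z)-2-methylbut-2-enoic acid] | C/C=C(/C)C(=O)O | starting material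
19 | 3β-angeloyloxy-4α-hydroxy-5α-eudesm-7(11)-en-8-one | C/C=C(/C)C(=O)O[C@H]1CC[C@]2(C)CC(=O)C(=C(C)C)C[C@H]2[C@]1(C)O | intermediate
20 | (3S,4S,5R,10R)-4-hydroxy-11-hydroperoxy-8-oxoeudesm-6-en-3-yl (Z)-2-methylbut-2-enoate | C/C=C(/C)C(=O)O[C@H]1CC[C@]2(C)CC(=O)C(C(C)(C)OO)=C[C@H]2[C@]1(C)O | target

**Step count and risks**
Total step count: 7. Longest linear sequence: 7 steps (1 → 20).

The three steps most likely to fail are steps 3, 6 and 7.

Step 3 (the proposed new method). The tetrasubstituted C4=C5 bond may hydroborate sluggishly or with boron at C5, and the C3 epimer ratio from the borane reduction is not secured. The fallback uses known chemistry only; it sets out from 8 and comes back at 11.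
- Dissolving-metal reduction of 8 (Li, NH3/THF, t-BuOH 1 equiv, −78 °C; NH3 evaporated; Me3SiCl, Et3N, THF, 0 °C) traps the regiodefined enolate as the trans-fused trimethylsilyl enol ether F1.
- Rubottom oxidation on the α face (m-CPBA, NaHCO3, CH2Cl2, 0 °C; then Bu4NF, THF, 0 °C) gives the 4α-hydroxy-3-ketone F2.
- NaBH4 (MeOH, 0 °C, axial hydride) gives diol ketal 11, which is hydrolysed with aqueous HCl/THF as in the last operation of step 3 to 12.
- Here C5 is set by the metal–ammonia reduction, C4 by oxidation of the enol ether and C3 by hydride, at the cost of two extra steps.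

Step 6. The 3β-hydroxyl is flanked by the fully substituted C4, so acyl transfer may be slow, and forcing it invites angelate to tiglate isomerisation. The fallback sets out from 17 and comes back at 19.
- 17 is acylated with the more reactive 2-[bis(2,2,2-trifluoroethoxy)phosphoryl]propanoic acid (EDC·HCl, DMAP cat., CH2Cl2, rt) to give the phosphonate ester F3.
- Still–Gennari olefination with acetaldehyde (KN(SiMe3)2 1.0 equiv, 18-crown-6, THF, −78 °C) then builds the Z-trisubstituted alkene on the ester, giving 19.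

Step 7. Hydrogen abstraction from the C12/C13 methyls (oxygen at C7) may compete with the desired C6–H abstraction, and the enone reacts slowly. The fallback makes the C11–O bond by a radical route; it sets out from 12 and comes back at 20.
- 12 is angeloylated as in step 6 to the keto angelate F4.
- Aerobic dehydrogenation (Pd(OCOCF3)2 5 mol %, DMSO 10 mol %, O2, AcOH, 80 °C) gives the 6-en-8-one F5; the regiochemistry is unambiguous because C10 is quaternary.
- α-Iodination (I2, pyridine, CH2Cl2, rt) gives the iodoenone F6.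
- Suzuki coupling with isopropenylboronic acid pinacol ester (Pd(PPh3)4 5 mol %, K3PO4, dioxane/H2O, 60 °C) gives the isopropenyl dienone F7.
- Isayama–Mukaiyama hydroperoxysilylation (Co(acac)2 10 mol %, Et3SiH, O2, ClCH2CH2Cl, rt) transfers a hydrogen atom to the terminal CH2 and traps the tertiary C11 radical with O2, giving the triethylsilyl peroxide F8; trapping at C6 instead of C11 is possible and would give a regioisomer to be separated.
- Desilylation (Bu4NF/AcOH, THF, 0 °C) gives 20.

**Further compounds**
F1 | step 3 | 8,8-ethylenedioxy-3-(trimethylsilyloxy)-11,12,13-trinor-5α-eudesm-3-ene | C[Si](C)(C)OC=1CC[C@]2(C)CC3(OCCO3)CC[C@H]2C=1C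
F2 | step 3 | 8,8-ethylenedioxy-4α-hydroxy-11,12,13-trinor-5α-eudesman-3-one (4β-methyl) | O=C1CC[C@]2(C)CC3(OCCO3)CC[C@H]2[C@]1(C)O
F3 | step 6 | 3β-{2-[bis(2,2,2-trifluoroethoxy)phosphoryl]propanoyloxy}-4α-hydroxy-5α-eudesm-7(11)-en-8-one (epimers at the phosphonate carbon) | CC(C(=O)O[C@H]1CC[C@]2(C)CC(=O)C(=C(C)C)C[C@H]2[C@]1(C)O)P(=O)(OCC(F)(F)F)OCC(F)(F)F
F4 | step 7 | 3β-angeloyloxy-4α-hydroxy-11,12,13-trinor-5α-eudesman-8-one | C/C=C(/C)C(=O)O[C@H]1CC[C@]2(C)CC(=O)CC[C@H]2[C@]1(C)O
F5 | step 7 | 3β-angeloyloxy-4α-hydroxy-11,12,13-trinor-5α-eudesm-6-en-8-one | C/C=C(/C)C(=O)O[C@H]1CC[C@]2(C)CC(=O)C=C[C@H]2[C@]1(C)O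
F6 | step 7 | 3β-angeloyloxy-4α-hydroxy-7-iodo-11,12,13-trinor-5α-eudesm-6-en-8-one | C/C=C(/C)C(=O)O[C@H]1CC[C@]2(C)CC(=O)C(I)=C[C@H]2[C@]1(C)O
F7 | step 7 | 3β-angeloyloxy-4α-hydroxy-5α-eudesma-6,11-dien-8-one | C/C=C(/C)C(=O)O[C@H]1CC[C@]2(C)CC(=O)C(C(C)=C)=C[C@H]2[C@]1(C)O
F8 | step 7 | 3β-angeloyloxy-4α-hydroxy-11-(triethylsilylperoxy)-5α-eudesm-6-en-8-one | C/C=C(/C)C(=O)O[C@H]1CC[C@]2(C)CC(=O)C(C(C)(C)OO[Si](CC)(CC)CC)=C[C@H]2[C@]1(C)O
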